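## Analysis of the target

Target 15 is a chalcone whose ring A is a phloroglucinol-derived benzene ring with five substituents: hydroxyls at C5 and C7, the enone carbonyl at C8, and a 3-hydroxy-2,2-dimethyl-dihydropyran ring fused through O1–C8a and C4–C4a. Ring B is a 4-hydroxyphenyl group attached through an E-configured Cα=Cβ bond. The only stereocentre is C3 (S), a secondary carbinol between the quaternary C2 and the benzylic C4; with no second stereocentre to relate it to, it has to be set by a chiral reagent or catalyst alone. The sensitive groups are the C7 hydroxyl ortho to the ketone, which can add to the enone and close a flavanone under base or strong acid, the enone itself (Michael acceptor, isomerises in light), and the easily oxidised trioxygenated ring A. The difficulty is regiochemical rather than stereochemical: three equivalent oxygens of the phloroglucinol core end in three different roles, the acyl group must sit at C8 and not at C6, and the heterocycle must be the six-membered chromanol and not the isomeric dihydrobenzofuran carrying a hydroxyisopropyl group. The strategy rests on the ketone carbon: it is bonded only to C8 of ring A and to Cα of the styryl unit, so it can be brought in as carbon monoxide between an aryl halide at C8 and a styrene that carries ring B.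

## Retrosynthetic reasoning

**Last operations (15 ⇐ 14 ⇐ 13).** The hydroxyls are unmasked in two stages. The O–CH2 acetal bonds at O5 and O7 are cut last, under mild acid, because the free C7 hydroxyl is the one that can cyclise onto the enone. Before that, the two O-acetyl bonds (at O3 and at the ring B oxygen) are cut under base while both oxygens ortho to the ketone are still capped. Thus 15 comes from the bis-acetal 14, and 14 from the diacetate 13.

**Key disconnection (13 ⇐ 10 + 11 + 12).** The bonds C8–C(=O) and C(=O)–Cα are cut together. This takes the ketone carbon out as carbon monoxide 11 and leaves the aryl iodide 10 and the styrene 12. Cutting at Cα=Cβ (aldol) would first require a C8 methyl ketone, and cutting only at C8–C(=O) (Friedel–Crafts acylation) would need a Lewis acid on an arene with acetal ethers and would leave the C6/C8 choice open. Here the iodide fixes the position and ring B arrives in one piece from a commercial compound. The forward reaction must take up CO before the alkene inserts and must give the linear E enone.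

**Iodide and acetate (10 ⇐ 9 ⇐ 8).** The C8–I bond is traced back to C8–H of acetate 9. The forward electrophilic iodination has to choose C8 over C6, and the difference in crowding between the two sites is relied on for that. The O3–acetyl bond is then cut to chromanol 8. The acetate keeps the secondary hydroxyl from capturing the aroyl–palladium intermediate, and it leaves in the same operation as the ring B acetate.

**Pyran ring (8 ⇐ 7 ⇐ 6).** The ring is opened at O1–C2, the bond between the phenol oxygen and the gem-dimethyl carbon, giving the epoxy phenol 7. This cut leaves the C3–O bond intact, so the stereocentre is carried in from the epoxide. The forward reaction is an acid-promoted opening at the tertiary epoxide carbon (6-endo). Attack at the secondary carbon (5-exo) is what a phenoxide would do, so 7 is released from its silyl ether 6 under buffered conditions and cyclised only under acid.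

**Stereocentre (6 ⇐ 5).** Removing the epoxide oxygen gives the prenyl arene 5, a trisubstituted alkene of the type R–CH=CMe2, for which chiral dioxirane epoxidation is dependable. All three ring oxygens are capped in 5, so the basic oxidising medium meets neither a phenoxide nor a free phenol.

**Carbon skeleton (5 ⇐ 4 ⇐ 2 + 3, 2 ⇐ 1).** The silyl group is removed to phenol 4, and the C4–C4a bond (arene carbon to allylic CH2) is cut to the bis-acetal phenol 2 and prenyl bromide 3. The two carbons ortho to the free hydroxyl of 2 are equivalent, so ortho-C-alkylation of its phenoxide gives one product, and the one free hydroxyl is exactly the oxygen that becomes O1. Phenol 2 is phloroglucinol 1 with two of its three equivalent hydroxyls etherified.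

## Alternatives that were turned down

**Alternative 1:** The flavanone ring of naringenin A1 is used as a masked chalcone, and the pyran ring is disconnected at C4–C4a and O1–C2 back to a tertiary propargyl aryl ether.
- **Forward key step:** heating the ether A2 (7,4'-bis-acetal of A1, 1,1-dimethylpropargyl group on the chelated 5-oxygen) should trigger propargyl Claisen rearrangement to C6, [1,5]-hydrogen shift and oxa-6π electrocyclisation, giving the pyranoflavanone A3.
- **For:** all fifteen chalcone carbons come from one cheap natural product. The cascade is regiospecific because only one carbon ortho to that oxygen is free. No pressure equipment is needed. On step count this alternative is stronger than the chosen route.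
- **Against:** A3 is a chromene, so the carbon next to the gem-dimethyl carbon has neither its oxygen nor its configuration. Both must be added by enantioselective epoxidation and regioselective hydride opening in the presence of the flavanone ketone, on a substrate with a racemic stereocentre at the flavanone C2 (diastereomer mixtures until the ring is opened). The flavanone-to-chalcone opening is an equilibrium that tends to lie on the flavanone side and can reverse in the final acid step. Alkylating a hydrogen-bonded, hindered hydroxyl with a tertiary propargyl electrophile is also slow.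
- **Comparison:** the chosen strategy sets C3 on a simple alkene with no other stereocentre present, and it forms the enone last and in the open form, so nothing has to survive redox steps or a ring-opening equilibrium.

**Alternative 2:** The pyran ring is cut at C4–C4a of a chroman-3-one.
- **Forward key step:** gold-catalysed N-oxide oxidation of the terminal alkyne of ether A4 gives an α-oxo gold carbene at the terminal carbon, which is attacked by the ortho arene carbon to close ketone A5. Asymmetric ketone reduction (CBS or transfer hydrogenation) then sets C3.
- **For:** ring size is not in question, the two ortho carbons are equivalent, and no phenol has to be masked and unmasked. It reaches the chromanol stage in one step fewer than steps 2–5 of the chosen route. On ring-size control it is stronger.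
- **Against:** tertiary propargyl ethers of electron-rich phenols ionise under carbophilic Lewis acids, and the activated alkyne can be attacked directly by the arene (hydroarylation to the chromene) before the oxidant adds. A5 has an acidic benzylic CH2 next to the ketone and is prone to enolisation and air oxidation. The reduction has to tell a CH2Ar from a CMe2(OAr) flank, which is plausible but less certain than dioxirane epoxidation of an R–CH=CMe2 alkene. The strategy also spends its key step on a ring that a prenyl group delivers from bulk chemicals, and leaves the harder problem, the acyl group at C8, unanswered.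
- **Comparison:** the chosen strategy gives a stereocentre from a well-behaved alkene class and puts its strategic step on the C8 acyl problem.

**Alternative 3:** The pyran ring is cut at C3–C4 and O1–C2.
- **Forward key step:** the ortho-quinone methide generated from hydroxymethyl phenol A6 is attacked at its methylene by the hydroxylated carbon of a chiral enamine of hydroxyacetone A7. The phenol oxygen then closes onto the ketone to give hemiketal A8.
- **For:** it is convergent, sets C3 by organocatalysis, and already carries the acetyl group at C8 from an acylphloroglucinol precursor. The chalcone would then follow by a plain aldol condensation and there is no C6/C8 question at all; on that point it is stronger.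
- **Against:** A8 has at C2 one methyl group and a hemiketal hydroxyl, not the gem-dimethyl tertiary ether. Converting it requires adding a methyl nucleophile to the ring-opened ketone while a second ketone (the C8 acetyl) is present. The pyran must then be re-closed at a tertiary carbinol under acid with acetal ethers on the ring, which brings back the ring-closure problem with more steps. Regiochemistry of the enamine (hydroxylated versus methyl carbon) and its enantiocontrol towards quinone methides are uncertain.
- **Comparison:** the chosen strategy gets C2 with both methyl groups from the prenyl unit at no cost and settles the acyl position through the iodide.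

Key step: step 8

Remark on the chemistry: the L-fructose-derived enantiomer of the Shi ketone (accessible from L-sorbose) is assumed to be available; the common D-fructose ketone would lead to the 3R series.

## Route

Step 1
Reactants: 1 phloroglucinol
Product: 2 3,5-bis(methoxymethoxy)phenol
Conditions: MOMCl (2.0 equiv), i-Pr2NEt (2.2 equiv), DMF, 0 °C → rt
Reagents that add atoms: chloromethyl methyl ether `COCCl`
Why: O-alkylation of three equivalent hydroxyls with two equivalents of the chloromethyl ether should give the bis-ether as the main component of a statistical mixture; the mono- and tris-ethers are separable and the mono-ether can be resubmitted. The acetal ethers withstand the basic, oxidative and palladium steps that follow and are removed by mild acid at the end.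

Step 2
Reactants: 2 3,5-bis(methoxymethoxy)phenol; 3 1-bromo-3-methylbut-2-ene
Product: 4 3,5-bis(methoxymethoxy)-2-(3-methylbut-2-en-1-yl)phenol
Conditions: NaH (1.05 equiv), toluene, 0 °C → rt; then 3 (1.1 equiv), rt
Reagents that add atoms: none
Why: ortho-C-alkylation of a sodium phenoxide in a non-polar solvent: the contact ion pair delivers the allylic bromide to the carbon next to the O–Na group through a cyclic transition state, whereas O-alkylation and para attack need a dissociated phenoxide. The two ortho carbons are equivalent and the para carbon is flanked by two acetal ethers.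

Step 3
Reactants: 4 3,5-bis(methoxymethoxy)-2-(3-methylbut-2-en-1-yl)phenol
Product: 5 [3,5-bis(methoxymethoxy)-2-(3-methylbut-2-en-1-yl)phenoxy]tri(propan-2-yl)silane
Conditions: i-Pr3SiCl, imidazole, DMF, rt
Reagents that add atoms: chlorotri(propan-2-yl)silane `CC(C)[Si](Cl)(C(C)C)C(C)C`
Why: Silylation of the phenol; the bulky silyl ether keeps the phenol from being deprotonated, oxidised or cyclised in the basic epoxidation medium and is later removed by fluoride without touching the acetal ethers.

Step 4
Reactants: 5 [3,5-bis(methoxymethoxy)-2-(3-methylbut-2-en-1-yl)phenoxy]tri(propan-2-yl)silane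
Product: 6 [2-{[(2S)-3,3-dimethyloxiran-2-yl]methyl}-3,5-bis(methoxymethoxy)phenoxy]tri(propan-2-yl)silane
Conditions: ent-Shi ketone (L-fructose-derived, 30 mol %), Oxone (2KHSO5·KHSO4·K2SO4), K2CO3, Bu4NHSO4, MeCN/CH2(OMe)2/aq. Na2B4O7 buffer (pH 10.5), 0 °C
Reagents that add atoms: potassium peroxymonosulfate `[K+].[O-]S(=O)(=O)OO`
Why: Shi epoxidation: the chiral dioxirane formed from the ketone and KHSO5 transfers oxygen to the trisubstituted alkene through a spiro transition state. The D-fructose ketone converts R–CH=CMe2 alkenes into R epoxides, so its L-configured enantiomer is used to set the 2S oxirane carbon, which becomes C3 of the target.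

Step 5
Reactants: 6 [2-{[(2S)-3,3-dimethyloxiran-2-yl]methyl}-3,5-bis(methoxymethoxy)phenoxy]tri(propan-2-yl)silane
Product: 8 (3S)-5,7-bis(methoxymethoxy)-2,2-dimethyl-3,4-dihydro-2H-chromen-3-ol, via phenol epoxide 7 (not isolated)
Conditions: Bu4NF, AcOH (1:1), THF, 0 °C; work-up; then CSA (10 mol %), CH2Cl2, −20 → 0 °C
Reagents that add atoms: none
Why: Fluoride buffered with AcOH frees the phenol without leaving a phenoxide; under Brønsted acid catalysis the epoxide then opens at its tertiary carbon, which carries most of the positive charge, by 6-endo attack of the phenol oxygen (O1–C2). The C3–O bond is not broken, so the 3S configuration comes unchanged from the epoxide.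

Step 6
Reactants: 8 (3S)-5,7-bis(methoxymethoxy)-2,2-dimethyl-3,4-dihydro-2H-chromen-3-ol
Product: 9 (3S)-5,7-bis(methoxymethoxy)-2,2-dimethyl-3,4-dihydro-2H-chromen-3-yl acetate
Conditions: Ac2O, pyridine, DMAP (cat.), CH2Cl2, rt
Reagents that add atoms: acetic anhydride `CC(=O)OC(C)=O`
Why: DMAP-catalysed acylation of the hindered secondary alcohol; the acetate keeps the hydroxyl from intercepting the aroyl–palladium species of step 8 as an ester.

Step 7
Reactants: 9 (3S)-5,7-bis(methoxymethoxy)-2,2-dimethyl-3,4-dihydro-2H-chromen-3-yl acetate
Product: 10 (3S)-8-iodo-5,7-bis(methoxymethoxy)-2,2-dimethyl-3,4-dihydro-2H-chromen-3-yl acetate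
Conditions: NIS (1.05 equiv), DMF, 0 °C, dark
Reagents that add atoms: N-iodosuccinimide `O=C1CCC(=O)N1I`
Why: Electrophilic aromatic iodination of a ring activated by three oxygen substituents. C8 lies between the ring oxygen, which is tied back in the pyran, and one acetal ether, whereas C6 is flanked by two freely rotating acetal ethers; 5,7-dialkoxychromans such as flavan-3-ol ethers are halogenated at C8 by N-halosuccinimides.

Step 8
Reactants: 10 (3S)-8-iodo-5,7-bis(methoxymethoxy)-2,2-dimethyl-3,4-dihydro-2H-chromen-3-yl acetate; 11 carbon monoxide; 12 4-ethenylphenyl acetate (4-acetoxystyrene)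
Product: 13 (3S)-8-[(2E)-3-(4-acetoxyphenyl)prop-2-enoyl]-5,7-bis(methoxymethoxy)-2,2-dimethyl-3,4-dihydro-2H-chromen-3-yl acetate
Conditions: Pd(dba)2 (5 mol %), di(1-adamantyl)-n-butylphosphine (10 mol %), Et3N (2 equiv), CO (10 bar), 12 (2.5 equiv), 1,4-dioxane, 100 °C
Reagents that add atoms: none
Why: Carbonylative Heck reaction of an aryl iodide with a styrene, a known route to chalcones. Zerovalent palladium inserts into the C8–I bond of 10, CO (11) inserts into the aryl–palladium bond to give an aroyl–palladium iodide, the alkene of 12 coordinates and inserts with the acyl group going to the terminal CH2 carbon and palladium to the benzylic carbon, and syn β-hydride elimination followed by loss of HI to Et3N returns zerovalent palladium and releases 13; the two new bonds are C8–C(=O) and C(=O)–Cα. No ring is closed and no stereocentre is formed; C3 is a spectator and its acetate keeps the hydroxyl from trapping the aroyl–palladium species. The selectivity that matters is carbonylative against direct Heck coupling: C8 carries two ortho oxygen substituents (O1 and the C7 acetal ether), which hinder coordination and insertion of the styrene at the aryl–palladium stage, while the small CO ligand inserts readily and moves the metal one atom away from the crowded ring, so that the alkene meets an accessible acyl–palladium centre. The bulky, electron-rich monophosphine keeps the acyl complex mono-ligated with a free site for the styrene, and moderate CO pressure with an excess of 12 balances CO uptake against blocking of that site. Regiochemistry of insertion follows from the benzyl-stabilised palladium alkyl, and the E geometry from β-hydride elimination through the conformer with aryl and aroyl groups anti, which also gives the more stable conjugated isomer. Acetal ethers, both acetates and the aryl alkyl ether are inert to these amine-buffered conditions.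

Step 9
Reactants: 13 (3S)-8-[(2E)-3-(4-acetoxyphenyl)prop-2-enoyl]-5,7-bis(methoxymethoxy)-2,2-dimethyl-3,4-dihydro-2H-chromen-3-yl acetate
Product: 14 (2E)-1-[(3S)-3-hydroxy-5,7-bis(methoxymethoxy)-2,2-dimethyl-3,4-dihydro-2H-chromen-8-yl]-3-(4-hydroxyphenyl)prop-2-en-1-one
Conditions: K2CO3, MeOH, 0 °C → rt; aq. NH4Cl work-up
Reagents that add atoms: none
Why: Base-mediated transesterification (methanolysis) of the aryl and the secondary acetate; K2CO3 acts as base and does not enter the balanced equation. Both oxygens ortho to the ketone are still etherified, so no phenoxide can add to the enone, and the ring B phenoxide formed in the flask makes the enone less electrophilic.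

Step 10
Reactants: 14 (2E)-1-[(3S)-3-hydroxy-5,7-bis(methoxymethoxy)-2,2-dimethyl-3,4-dihydro-2H-chromen-8-yl]-3-(4-hydroxyphenyl)prop-2-en-1-one
Product: 15 (2E)-1-[(3S)-3,5,7-trihydroxy-2,2-dimethyl-3,4-dihydro-2H-chromen-8-yl]-3-(4-hydroxyphenyl)prop-2-en-1-one
Conditions: HCl (1.5 M, MeOH/H2O), rt, dark, argon
Reagents that add atoms: none
Why: Acid-catalysed acetal exchange with MeOH removes the two aryl methoxymethyl ethers. Dilute acid at room temperature is used so that the liberated C7 hydroxyl does not add to the enone and the tertiary ether O1–C2 stays intact; C3 is not involved.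

## Compound list

```
1 | phloroglucinol (benzene-1,3,5-triol) | Oc1cc(O)cc(O)c1 | starting material
2 | 3,5-bis(methoxymethoxy)phenol | COCOc1cc(O)cc(OCOC)c1 | intermediate
3 | 1-bromo-3-methylbut-2-ene | CC(C)=CCBr | starting material
4 | 3,5-bis(methoxymethoxy)-2-(3-methylbut-2-en-1-yl)phenol | CC(C)=CCc1c(O)cc(OCOC)cc1OCOC | intermediate
5 | [3,5-bis(methoxymethoxy)-2-(3-methylbut-2-en-1-yl)phenoxy]tri(propan-2-yl)silane | CC(C)=CCc1c(O[Si](C(C)C)(C(C)C)C(C)C)cc(OCOC)cc1OCOC | intermediate
6 | [2-{[(2S)-3,3-dimethyloxiran-2-yl]methyl}-3,5-bis(methoxymethoxy)phenoxy]tri(propan-2-yl)silane | CC(C)[Si](Oc1cc(OCOC)cc(OCOC)c1C[C@@H]1OC1(C)C)(C(C)C)C(C)C | intermediate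
7 | 2-{[(2S)-3,3-dimethyloxiran-2-yl]methyl}-3,5-bis(methoxymethoxy)phenol | Oc1cc(OCOC)cc(OCOC)c1C[C@@H]1OC1(C)C | intermediate
8 | (3S)-5,7-bis(methoxymethoxy)-2,2-dimethyl-3,4-dihydro-2H-chromen-3-ol | CC1(C)Oc2cc(OCOC)cc(OCOC)c2C[C@@H]1O | intermediate
9 | (3S)-5,7-bis(methoxymethoxy)-2,2-dimethyl-3,4-dihydro-2H-chromen-3-yl acetate | CC1(C)Oc2cc(OCOC)cc(OCOC)c2C[C@@H]1OC(C)=O | intermediate
10 | (3S)-8-iodo-5,7-bis(methoxymethoxy)-2,2-dimethyl-3,4-dihydro-2H-chromen-3-yl acetate | CC1(C)Oc2c(c(OCOC)cc(OCOC)c2I)C[C@@H]1OC(C)=O | intermediate
11 | carbon monoxide | [C-]#[O+] | starting material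
12 | 4-ethenylphenyl acetate (4-acetoxystyrene) | CC(=O)Oc1ccc(C=C)cc1 | starting material
13 | (3S)-8-[(2E)-3-(4-acetoxyphenyl)prop-2-enoyl]-5,7-bis(methoxymethoxy)-2,2-dimethyl-3,4-dihydro-2H-chromen-3-yl acetate | CC1(C)Oc2c(c(OCOC)cc(OCOC)c2C(=O)/C=C/c2ccc(OC(C)=O)cc2)C[C@@H]1OC(C)=O | intermediate
14 | (2E)-1-[(3S)-3-hydroxy-5,7-bis(methoxymethoxy)-2,2-dimethyl-3,4-dihydro-2H-chromen-8-yl]-3-(4-hydroxyphenyl)prop-2-en-1-one | CC1(C)Oc2c(c(OCOC)cc(OCOC)c2C(=O)/C=C/c2ccc(O)cc2)C[C@@H]1O | intermediate
15 | (2E)-1-[(3S)-3,5,7-trihydroxy-2,2-dimethyl-3,4-dihydro-2H-chromen-8-yl]-3-(4-hydroxyphenyl)prop-2-en-1-one | CC1(C)Oc2c(c(O)cc(O)c2C(=O)/C=C/c2ccc(O)cc2)C[C@@H]1O | target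
```

## Step count and least certain steps

Total step count: 10. Longest linear sequence: 10 steps (1 → 15); 3, 11 and 12 are commercial and enter at steps 2 and 8.

**Step 8 (key step).**
- **What may go wrong:** direct Heck coupling without CO uptake; stalling of styrene insertion at the crowded aroyl–palladium stage, followed by hydrolysis or reduction of the acyl complex and deposition of palladium; thermal polymerisation of the styrene at 100 °C.
- **Fallback:** it gives up the carbonylation and sets out from 10. Stille coupling with tributyl(1-ethoxyethenyl)stannane (PdCl2(PPh3)2, toluene, 100 °C) should give the enol ether (3S)-8-(1-ethoxyethenyl)-5,7-bis(methoxymethoxy)-2,2-dimethyl-3,4-dihydro-2H-chromen-3-yl acetate F1. Brief treatment with cold dilute aqueous HCl in THF converts it into the methyl ketone (3S)-8-acetyl-5,7-bis(methoxymethoxy)-2,2-dimethyl-3,4-dihydro-2H-chromen-3-yl acetate F2. Claisen–Schmidt condensation of F2 with 4-(methoxymethoxy)benzaldehyde (KOH, EtOH/H2O, rt), during which the C3 acetate is saponified, should give the chalcone (2E)-1-[(3S)-3-hydroxy-5,7-bis(methoxymethoxy)-2,2-dimethyl-3,4-dihydro-2H-chromen-8-yl]-3-[4-(methoxymethoxy)phenyl]prop-2-en-1-one F3. The acid conditions of step 10 then remove its three acetal ethers, and the route is rejoined at 15.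

**Step 5.**
- **What may go wrong:** opening of the epoxide at its secondary carbon (5-exo), either by phenoxide during desilylation or in competition under acid, which leads to the dihydrobenzofuran carbinol series; hydride shift in the tertiary cation; partial loss of an acetal ether under acid.
- **Fallback:** it forms the ring before the oxygen is introduced and sets out from 4. Dehydrogenative cyclisation with DDQ (toluene, 80 °C) should give the chromene 5,7-bis(methoxymethoxy)-2,2-dimethyl-2H-chromene F4. Jacobsen epoxidation follows, with (S,S)-N,N'-bis(3,5-di-tert-butylsalicylidene)cyclohexane-1,2-diaminomanganese chloride (a (salen)MnCl complex of trivalent manganese), aqueous NaOCl and 4-phenylpyridine N-oxide in CH2Cl2 at 0 °C. It should give (3S,4S)-3,4-epoxy-5,7-bis(methoxymethoxy)-2,2-dimethylchroman F5. F5 is expected to be solvolytically labile because of the electron-rich ring, which is why this is not the main route, so it is used crude. LiAlH4 (THF, 0 °C) delivers hydride to the benzylic C4 and returns the route to 8.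

**Step 2.**
- **What may go wrong:** O-alkylation, attack at the para carbon C4, and double alkylation of the electron-rich phenoxide.
- **Fallback:** it replaces intermolecular C-alkylation by a sigmatropic shift and sets out from 2. Copper-catalysed etherification with 3-chloro-3-methylbut-1-yne (CuCl2 cat., DBU, MeCN, 0 °C) should give 1,3-bis(methoxymethoxy)-5-[(2-methylbut-3-yn-2-yl)oxy]benzene F6. Lindlar semihydrogenation (H2, Pd/CaCO3 poisoned with Pb(OAc)2, quinoline, EtOAc) gives 1,3-bis(methoxymethoxy)-5-[(2-methylbut-3-en-2-yl)oxy]benzene F7. Aromatic Claisen rearrangement on heating in toluene then delivers the prenyl group to one of the two equivalent ortho carbons and returns to 4.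

**Step 7.**
- **What may go wrong:** iodination at C6 instead of C8, or double iodination.
- **Fallback:** it replaces the steric preference of the electrophile by a directed metal–halogen exchange and sets out from 8. Exhaustive iodination (NIS, 2.2 equiv, DMF) should give (3S)-6,8-diiodo-5,7-bis(methoxymethoxy)-2,2-dimethyl-3,4-dihydro-2H-chromen-3-ol F8. i-PrMgCl·LiCl (2.1 equiv, the first equivalent deprotonating the C3 hydroxyl; THF, −40 °C) is expected to exchange the C6 iodine, which is flanked by two chelating acetal ethers. Protonation with aq. NH4Cl gives (3S)-8-iodo-5,7-bis(methoxymethoxy)-2,2-dimethyl-3,4-dihydro-2H-chromen-3-ol F9, and acetylation as in step 6 rejoins the route at 10.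

## Further compounds

```
F1 | step 8 | (3S)-8-(1-ethoxyethenyl)-5,7-bis(methoxymethoxy)-2,2-dimethyl-3,4-dihydro-2H-chromen-3-yl acetate | CC1(C)Oc2c(c(OCOC)cc(OCOC)c2C(=C)OCC)C[C@@H]1OC(C)=O
F2 | step 8 | (3S)-8-acetyl-5,7-bis(methoxymethoxy)-2,2-dimethyl-3,4-dihydro-2H-chromen-3-yl acetate | CC1(C)Oc2c(c(OCOC)cc(OCOC)c2C(C)=O)C[C@@H]1OC(C)=O
F3 | step 8 | (2E)-1-[(3S)-3-hydroxy-5,7-bis(methoxymethoxy)-2,2-dimethyl-3,4-dihydro-2H-chromen-8-yl]-3-[4-(methoxymethoxy)phenyl]prop-2-en-1-one | CC1(C)Oc2c(c(OCOC)cc(OCOC)c2C(=O)/C=C/c2ccc(OCOC)cc2)C[C@@H]1O
F4 | step 5 | 5,7-bis(methoxymethoxy)-2,2-dimethyl-2H-chromene | CC1(C)C=Cc2c(OCOC)cc(OCOC)cc2O1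
F5 | step 5 | (3S,4S)-3,4-epoxy-5,7-bis(methoxymethoxy)-2,2-dimethylchroman | CC1(C)Oc2cc(OCOC)cc(OCOC)c2[C@@H]2O[C@H]12
F6 | step 2 | 1,3-bis(methoxymethoxy)-5-[(2-methylbut-3-yn-2-yl)oxy]benzene | C#CC(C)(C)Oc1cc(OCOC)cc(OCOC)c1
F7 | step 2 | 1,3-bis(methoxymethoxy)-5-[(2-methylbut-3-en-2-yl)oxy]benzene | C=CC(C)(C)Oc1cc(OCOC)cc(OCOC)c1
F8 | step 7 | (3S)-6,8-diiodo-5,7-bis(methoxymethoxy)-2,2-dimethyl-3,4-dihydro-2H-chromen-3-ol | CC1(C)Oc2c(I)c(OCOC)c(I)c(OCOC)c2C[C@@H]1O
F9 | step 7 | (3S)-8-iodo-5,7-bis(methoxymethoxy)-2,2-dimethyl-3,4-dihydro-2H-chromen-3-ol | CC1(C)Oc2c(I)c(OCOC)cc(OCOC)c2C[C@@H]1O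
A1 | alternative 1 | naringenin (5,7-dihydroxy-2-(4-hydroxyphenyl)chroman-4-one, racemic) | O=C1CC(c2ccc(O)cc2)Oc2cc(O)cc(O)c12
A2 | alternative 1 | 7-(methoxymethoxy)-2-[4-(methoxymethoxy)phenyl]-5-[(2-methylbut-3-yn-2-yl)oxy]chroman-4-one (racemic) | C#CC(C)(C)Oc1cc(OCOC)cc2OC(c3ccc(OCOC)cc3)CC(=O)c12
A3 | alternative 1 | racemic flavanone with a 2,2-dimethyl-2H-pyran ring fused at O5/C6 and methoxymethyl ethers at O7 and O4' | CC1(C)C=Cc2c(OCOC)cc3OC(c4ccc(OCOC)cc4)CC(=O)c3c2O1
A4 | alternative 2 | 1,3-bis(methoxymethoxy)-5-[(2-methylbut-3-yn-2-yl)oxy]benzene | C#CC(C)(C)Oc1cc(OCOC)cc(OCOC)c1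
A5 | alternative 2 | 5,7-bis(methoxymethoxy)-2,2-dimethylchroman-3-one | CC1(C)Oc2cc(OCOC)cc(OCOC)c2CC1=O
A6 | alternative 3 | 1-[2-hydroxy-3-(hydroxymethyl)-4,6-bis(methoxymethoxy)phenyl]ethanone | CC(=O)c1c(O)c(CO)c(OCOC)cc1OCOC
A7 | alternative 3 | hydroxyacetone (1-hydroxypropan-2-one) | CC(=O)CO
A8 | alternative 3 | 1-[(3S)-2,3-dihydroxy-5,7-bis(methoxymethoxy)-2-methylchroman-8-yl]ethanone (anomeric mixture at C2) | CC1(O)Oc2c(c(OCOC)cc(OCOC)c2C(C)=O)C[C@@H]1O
```
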